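**Strategy.** The route rests on forming the butenolide C13=C14 bond last. Ring-closing metathesis of the acrylate ester of a 2-alkylallyl alcohol closes the five-membered lactone (O–C15–C14=C13–C16) on the fully functionalised, unprotected halimane core. The step exploits that these are the only olefins open to the catalyst: the ring-fusion C5=C10 olefin is tetrasubstituted between quaternary C4 and C9 and cannot enter metathesis. The core comes from a catalytic asymmetric Diels–Alder reaction of a ring-A siloxydiene (C4 set by CBS desymmetrisation of a 2,2-disubstituted 1,3-dione) with tiglaldehyde (C8, C9), Saegusa oxidation to the C5=C10 enone and CBS reduction (C6).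

Key step: step 19

Remark on numbering: halimane locants are used. Ring A is C1–C5 plus C10 (C3 ketone; C4 carries C19 methyl and the C18 acyloxymethyl). Ring B is C5–C10 (C6 carbinol; C17 methyl on C8; C20 methyl on C9). The side chain is C11–C12–C13(=C14–C15(=O)–O–C16).

Remark (assumption): the sense of both CBS reductions follows the usual large/small model. For step 7 the catalyst antipode is the one that exposes the C2-Si face of the enal, taken here as the (R)-series by the formyl C–H···O model; the antipodal catalyst is equally available should the sense prove opposite.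

Step 1
Reactants: 1 2-methylcyclohexane-1,3-dione
Product: 2 2-(hydroxymethyl)-2-methylcyclohexane-1,3-dione
Conditions: 37 % aq. HCHO (excess), cat. Et3N, THF/H2O, rt
Reagents that add atoms: formaldehyde C=O
Why: Aldol hydroxymethylation of the acidic dione at its only nucleophilic carbon creates the (still prochiral) quaternary C4; the adduct cannot dehydrate and excess formaldehyde should hold the retro-aldol equilibrium on the product side.

Step 2
Reactants: 2 2-(hydroxymethyl)-2-methylcyclohexane-1,3-dione
Product: 3 2-{[(2-methoxypropan-2-yl)oxy]methyl}-2-methylcyclohexane-1,3-dione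
Conditions: 2-methoxypropene, PPTS (cat.), CH2Cl2, 0 °C; Et3N quench
Reagents that add atoms: 2-methoxypropene COC(C)=C
Why: Acid-catalysed addition of the primary alcohol to the enol ether (mixed-ketal, MOP, protection) should block retro-aldol loss of formaldehyde and make the C18 arm clearly larger than the methyl group for step 3.

Step 3
Reactants: 3 2-{[(2-methoxypropan-2-yl)oxy]methyl}-2-methylcyclohexane-1,3-dione
Product: 5 (4aS,8aS)-2,2,4a-trimethylhexahydro-4H-1,3-benzodioxin-5-one (cis-fused acetonide), via hydroxy ketone MOP ether 4 (not isolated)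
Conditions: (R)-Me-CBS (0.2 equiv), catecholborane (1.1 equiv), toluene, −78 °C; MeOH; then CSA (cat.), CH2Cl2, 0 °C
Reagents that add atoms: none
Why: Corey–Bakshi–Shibata desymmetrising reduction, in which the catalyst binds the carbonyl lone pair anti to the quaternary carbon and should give the (S)-carbinol at the carbonyl whose required face lies anti to the larger CH2O-MOP arm (OH cis to CH2O), which fixes C4 as needed; acid then closes the hydroxy mixed ketal to the acetonide with loss of methanol.

Step 4
Reactants: 5 (4aS,8aS)-2,2,4a-trimethylhexahydro-4H-1,3-benzodioxin-5-one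
Product: 6 (4aS,8aS)-2,2,4a-trimethyl-4a,7,8,8a-tetrahydro-4H-1,3-benzodioxin-5-yl trifluoromethanesulfonate
Conditions: KHMDS, THF, −78 °C; PhNTf2, −78 → 0 °C
Reagents that add atoms: N-phenylbis(trifluoromethanesulfonimide) O=S(=O)(N(c1ccccc1)S(=O)(=O)C(F)(F)F)C(F)(F)F
Why: The ketone can enolise only toward C10 because C4 is quaternary, and O-triflation of that enolate gives the C5=C10 enol triflate.

Step 5
Reactants: 6 enol triflate; 7 tributyl(1-ethoxyvinyl)stannane
Product: 9 1-[(4aS,8aS)-2,2,4a-trimethyl-4a,7,8,8a-tetrahydro-4H-1,3-benzodioxin-5-yl]ethan-1-one, via 2-ethoxydiene 8 (not isolated)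
Conditions: Pd(PPh3)4 (5 mol %), LiCl (3 equiv), THF, 65 °C; then 5 % aq. oxalic acid, THF, 0 °C
Reagents that add atoms: water O
Why: Stille coupling of the enol triflate with the α-alkoxyvinylstannane (an acetyl anion equivalent) forms the C5–C6 bond, and mild hydrolysis of the very labile enol ether unmasks the methyl ketone without touching the acetonide.

Step 6
Reactants: 9 ring-A methyl enone
Product: 10 tert-butyldimethyl({1-[(4aS,8aS)-2,2,4a-trimethyl-4a,7,8,8a-tetrahydro-4H-1,3-benzodioxin-5-yl]vinyl}oxy)silane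
Conditions: TBSOTf, Et3N, CH2Cl2, −78 → 0 °C
Reagents that add atoms: tert-butyldimethylsilyl triflate CC(C)(C)[Si](C)(C)OS(=O)(=O)C(F)(F)F
Why: Soft enolisation at the acetyl methyl group, the only α-position, gives the cross-conjugated 2-siloxydiene C10=C5–C6(OTBS)=C7.

Step 7
Reactants: 10 ring-A 2-siloxydiene; 11 (E)-2-methylbut-2-enal (tiglaldehyde)
Product: 12 tricyclic Diels–Alder adduct (3S,4S,8S,9R; C5=C6 TBS enol ether; C9 carries CH3 and CHO; C8 and C9 methyl groups cis; mixture at C10)
Conditions: (R)-o-tolyl-CBS-oxazaborolidine·HNTf2 (20 mol %), CH2Cl2, −78 → −40 °C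
Reagents that add atoms: none
Why: Catalytic enantioselective Diels–Alder reaction with a chiral oxazaborolidinium Lewis acid, in which the siloxy group sends the nucleophilic C7 terminus to the enal β-carbon (C8) and C10 to the α-carbon (C9), suprafacial addition to the (E)-enal makes the C8 and C9 methyl groups cis, and the catalyst should expose the C2-Si face of the bound s-trans enal and so fix C8 and C9 absolutely; the diene face and endo/exo preference only affect C10, which is lost in step 8.

Step 8
Reactants: 12 Diels–Alder adduct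
Product: 13 tricyclic enone aldehyde (3S,4S,8S,9R; C6 ketone; C5=C10; C9–CHO)
Conditions: Pd(OAc)2 (1.1 equiv), MeCN, rt → 40 °C
Reagents that add atoms: none
Why: Saegusa–Ito oxidation, in which Pd(II) takes over the regiodefined enol silane at C5 and β-hydride elimination can only use H-10 because C4 is quaternary, so either C10 epimer should give the tetrasubstituted C5=C10 enone.

Step 9
Reactants: 13 enone aldehyde
Product: 14 tricyclic 9-vinyl enone (3S,4S,8S,9R)
Conditions: Ph3PCH3Br, KHMDS, THF, 0 °C; then 13, −78 → 0 °C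
Reagents that add atoms: methyltriphenylphosphonium bromide C[P+](c1ccccc1)(c1ccccc1)c1ccccc1.[Br-]
Why: Wittig methylenation is chemoselective for the aldehyde, which has no α-hydrogen and cannot epimerise, over the conjugated and peri-shielded C6 ketone.

Step 10
Reactants: 14 9-vinyl enone
Product: 15 (6S)-allylic alcohol (3S,4S,6S,8S,9R)
Conditions: (R)-Me-CBS (0.5 equiv), catecholborane (2 equiv), toluene, −78 → −40 °C
Reagents that add atoms: none
Why: Corey–Bakshi–Shibata reduction, in which the catalyst binds the carbonyl lone pair on the C7 side (the C5 side is blocked by the quaternary C4) and should deliver hydride to the face that gives the (6S)-alcohol; catecholborane is chosen because it does not hydroborate the vinyl group at low temperature.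

Step 11
Reactants: 15 (6S)-allylic alcohol
Product: 16 6-O-TBS ether (3S,4S,6S,8S,9R)
Conditions: TBSOTf, 2,6-lutidine, CH2Cl2, −78 → 0 °C
Reagents that add atoms: tert-butyldimethylsilyl triflate CC(C)(C)[Si](C)(C)OS(=O)(=O)C(F)(F)F
Why: Silylation of the hindered secondary allylic alcohol with the reactive silyl triflate protects C6 for the later oxidation at C3.

Step 12
Reactants: 16 6-O-TBS ether; 17 2-bromoprop-2-en-1-ol
Product: 19 C16 allylic alcohol with side chain CH2CH2C(=CH2)CH2OH on C9, via B-alkyl-9-BBN 18 (not isolated)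
Conditions: 9-BBN dimer, THF, 0 °C → rt; then 17, PdCl2(dppf) (5 mol %), AsPh3, Cs2CO3, DMF/H2O, rt
Reagents that add atoms: none
Why: Anti-Markovnikov hydroboration of the vinyl group (the tetrasubstituted olefin is inert to 9-BBN) followed by B-alkyl Suzuki–Miyaura coupling with the vinyl bromide forms C12–C13 and installs the C13 methylene and the free C16 hydroxyl in one operation.

Step 13
Reactants: 19 C16 allylic alcohol
Product: 20 C16 acrylate
Conditions: acryloyl chloride, i-Pr2NEt, CH2Cl2, −78 → 0 °C
Reagents that add atoms: acryloyl chloride C=CC(Cl)=O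
Why: O-Acylation of the only free hydroxyl, a primary allylic alcohol, with the acid chloride brings in C14 and C15.

Step 14
Reactants: 20 C16 acrylate
Product: 21 C3,C18-diol (3S,4S,6S,8S,9R)
Conditions: PPTS, MeOH, rt → 40 °C
Reagents that add atoms: none
Why: Acid-catalysed transketalisation to methanol removes the acetonide while the hindered secondary TBS ether and the acrylate should persist under these mild conditions.

Step 15
Reactants: 22 3-(4-hydroxyphenyl)propanoic acid
Product: 24 3-{4-[(tert-butyldimethylsilyl)oxy]phenyl}propanoic acid, via bis-TBS silyl ester 23 (not isolated)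
Conditions: TBSCl (2.2 equiv), imidazole, DMF, rt; then AcOH/THF/H2O, rt
Reagents that add atoms: tert-butyldimethylsilyl chloride CC(C)(C)[Si](C)(C)Cl
Why: Silylation of both acidic groups followed by selective hydrolysis of the labile silyl ester leaves the more robust aryl silyl ether.

Step 16
Reactants: 21 C3,C18-diol; 24 TBS-protected acid
Product: 25 C18 ester (C3–OH free; 3S,4S,6S,8S,9R)
Conditions: EDC·HCl, DMAP (cat.), CH2Cl2, 0 °C → rt
Reagents that add atoms: none
Why: Steglich esterification should acylate the primary C18 hydroxyl in preference to the secondary C3 hydroxyl, which is flanked by the quaternary C4; C6 and the phenol are silylated.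

Step 17
Reactants: 25 C18 ester
Product: 26 C3 ketone (6-O-TBS, aryl-O-TBS; 4S,6S,8S,9R)
Conditions: Dess–Martin periodinane, pyridine, CH2Cl2, 0 °C → rt
Reagents that add atoms: none
Why: Dess–Martin oxidation of the only free hydroxyl gives the C3 ketone; C4 is quaternary, so neither epimerisation nor β-elimination of the acyloxymethyl group is possible.

Step 18
Reactants: 26 C3 ketone
Product: 27 fully deprotected acrylate diene (4S,6S,8S,9R)
Conditions: HF·pyridine, pyridine, THF, 0 °C → rt
Reagents that add atoms: none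
Why: Fluoride-mediated cleavage of the alkyl and aryl silyl ethers under buffered conditions should spare the acrylate, the C18 ester and the acid-sensitive C6 allylic alcohol.

Step 19
Reactants: 27 fully deprotected acrylate diene
Product: 28 CNP0301014.1 (target)
Conditions: Grubbs second-generation catalyst (10 mol %), CH2Cl2 (2 mM), 40 °C
Reagents that add atoms: none
Why: Ring-closing olefin metathesis: the ruthenium alkylidene engages the two terminal olefins of 27 (the acrylate CH=CH2 carrying C14 and the 1,1-disubstituted C13=CH2) by [2+2] cycloaddition and cycloreversion through ruthenacyclobutanes and expels ethylene, so C13=C14 is the last bond formed. The closest known reaction type is the RCM of acrylates of 2-substituted allylic alcohols to β-substituted butenolides with N-heterocyclic-carbene ruthenium catalysts. The ring closed is the five-membered α,β-unsaturated γ-lactone (O–C15(=O)–C14=C13–C16), closed between two olefin termini held five atoms apart by the ester tether, which can only give the endocyclic cis olefin. No stereocentre is created, and C4, C6, C8 and C9 are remote from the reacting olefins and untouched. The selectivity needed is chemoselectivity among three olefins and against acrylate cross-dimerisation: the C5=C10 olefin is tetrasubstituted and flanked by the quaternary C4 and C9, hence inert to the carbene, and high dilution favours the five-ring closure. The free C6 hydroxyl, phenol, ketone and esters are tolerated by the catalyst, which lets the step run on the unprotected compound.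

**Compound list**

1 | 2-methylcyclohexane-1,3-dione | CC1C(=O)CCCC1=O | starting material
2 | 2-(hydroxymethyl)-2-methylcyclohexane-1,3-dione | CC1(CO)C(=O)CCCC1=O | intermediate
3 | 2-{[(2-methoxypropan-2-yl)oxy]methyl}-2-methylcyclohexane-1,3-dione | CC1(COC(C)(C)OC)C(=O)CCCC1=O | intermediate
4 | (2S,3S)-3-hydroxy-2-{[(2-methoxypropan-2-yl)oxy]methyl}-2-methylcyclohexan-1-one (not isolated) | O=C1CCC[C@H](O)[C@]1(C)COC(C)(C)OC | intermediate
5 | (4aS,8aS)-2,2,4a-trimethylhexahydro-4H-1,3-benzodioxin-5-one | O=C1CCC[C@@H]2OC(C)(C)OC[C@]12C | intermediate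
6 | (4aS,8aS)-2,2,4a-trimethyl-4a,7,8,8a-tetrahydro-4H-1,3-benzodioxin-5-yl trifluoromethanesulfonate | FC(F)(F)S(=O)(=O)OC1=CCC[C@@H]2OC(C)(C)OC[C@]12C | intermediate
7 | tributyl(1-ethoxyvinyl)stannane | CCCC[Sn](CCCC)(CCCC)C(=C)OCC | starting material
8 | (4aS,8aS)-5-(1-ethoxyvinyl)-2,2,4a-trimethyl-4a,7,8,8a-tetrahydro-4H-1,3-benzodioxine (not isolated) | CCOC(=C)C1=CCC[C@@H]2OC(C)(C)OC[C@]12C | intermediate
9 | 1-[(4aS,8aS)-2,2,4a-trimethyl-4a,7,8,8a-tetrahydro-4H-1,3-benzodioxin-5-yl]ethan-1-one | CC(=O)C1=CCC[C@@H]2OC(C)(C)OC[C@]12C | intermediate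
10 | tert-butyldimethyl({1-[(4aS,8aS)-2,2,4a-trimethyl-4a,7,8,8a-tetrahydro-4H-1,3-benzodioxin-5-yl]vinyl}oxy)silane | C=C(O[Si](C)(C)C(C)(C)C)C1=CCC[C@@H]2OC(C)(C)OC[C@]12C | intermediate
11 | (E)-2-methylbut-2-enal (tiglaldehyde) | C/C=C(\C)C=O | starting material
12 | Diels–Alder adduct: C3/C18 acetonide, C5=C6 TBS enol ether, C9 (CH3, CHO), C8 CH3 cis to C9 CH3; 3S,4S,8S,9R; C10 epimer mixture | C[C@H]1CC(O[Si](C)(C)C(C)(C)C)=C2C(CC[C@@H]3OC(C)(C)OC[C@]23C)[C@]1(C)C=O | intermediate
13 | enone aldehyde: C3/C18 acetonide, C6 ketone, C5=C10, C9–CHO; 3S,4S,8S,9R | C[C@H]1CC(=O)C2=C(CC[C@@H]3OC(C)(C)OC[C@]23C)[C@]1(C)C=O | intermediate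
14 | 9-vinyl enone: as 13 with C9–CH=CH2; 3S,4S,8S,9R | C[C@H]1CC(=O)C2=C(CC[C@@H]3OC(C)(C)OC[C@]23C)[C@]1(C)C=C | intermediate
15 | (6S)-allylic alcohol: as 14 with C6–OH; 3S,4S,6S,8S,9R | C[C@H]1C[C@H](O)C2=C(CC[C@@H]3OC(C)(C)OC[C@]23C)[C@]1(C)C=C | intermediate
16 | 6-O-TBS ether of 15 | C[C@H]1C[C@H](O[Si](C)(C)C(C)(C)C)C2=C(CC[C@@H]3OC(C)(C)OC[C@]23C)[C@]1(C)C=C | intermediate
17 | 2-bromoprop-2-en-1-ol | OCC(Br)=C | starting material
18 | B-alkyl-9-BBN from 16 (boron on C12; not isolated) | C[C@H]1C[C@H](O[Si](C)(C)C(C)(C)C)C2=C(CC[C@@H]3OC(C)(C)OC[C@]23C)[C@]1(C)CCB1C2CCCC1CCC2 | intermediate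
19 | C16 allylic alcohol: C9–CH2CH2C(=CH2)CH2OH, 6-O-TBS, C3/C18 acetonide | C[C@H]1C[C@H](O[Si](C)(C)C(C)(C)C)C2=C(CC[C@@H]3OC(C)(C)OC[C@]23C)[C@]1(C)CCC(=C)CO | intermediate
20 | C16 acrylate of 19 | C[C@H]1C[C@H](O[Si](C)(C)C(C)(C)C)C2=C(CC[C@@H]3OC(C)(C)OC[C@]23C)[C@]1(C)CCC(=C)COC(=O)C=C | intermediate
21 | C3,C18-diol: 6-O-TBS, C16 acrylate; 3S,4S,6S,8S,9R | C[C@H]1C[C@H](O[Si](C)(C)C(C)(C)C)C2=C(CC[C@H](O)[C@]2(C)CO)[C@]1(C)CCC(=C)COC(=O)C=C | intermediate
22 | 3-(4-hydroxyphenyl)propanoic acid | OC(=O)CCc1ccc(O)cc1 | starting material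
23 | tert-butyldimethylsilyl 3-{4-[(tert-butyldimethylsilyl)oxy]phenyl}propanoate (not isolated) | CC(C)(C)[Si](C)(C)OC(=O)CCc1ccc(O[Si](C)(C)C(C)(C)C)cc1 | intermediate
24 | 3-{4-[(tert-butyldimethylsilyl)oxy]phenyl}propanoic acid | OC(=O)CCc1ccc(O[Si](C)(C)C(C)(C)C)cc1 | intermediate
25 | C18 ester: C3–OH, 6-O-TBS, aryl-O-TBS, C16 acrylate | C[C@H]1C[C@H](O[Si](C)(C)C(C)(C)C)C2=C(CC[C@H](O)[C@]2(C)COC(=O)CCc2ccc(O[Si](C)(C)C(C)(C)C)cc2)[C@]1(C)CCC(=C)COC(=O)C=C | intermediate
26 | C3 ketone: 6-O-TBS, aryl-O-TBS, C16 acrylate; 4S,6S,8S,9R | C[C@H]1C[C@H](O[Si](C)(C)C(C)(C)C)C2=C(CCC(=O)[C@]2(C)COC(=O)CCc2ccc(O[Si](C)(C)C(C)(C)C)cc2)[C@]1(C)CCC(=C)COC(=O)C=C | intermediate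
27 | deprotected acrylate diene: C6–OH, phenol, C13=CH2, C16-O-acryloyl; 4S,6S,8S,9R | C[C@H]1C[C@H](O)C2=C(CCC(=O)[C@]2(C)COC(=O)CCc2ccc(O)cc2)[C@]1(C)CCC(=C)COC(=O)C=C | intermediate
28 | CNP0301014.1: (4S,6S,8S,9R)-6-hydroxy-3-oxo-4-{[3-(4-hydroxyphenyl)propanoyloxy]methyl}halima-5(10),13-dien-15,16-olide | C[C@H]1C[C@H](O)C2=C(CCC(=O)[C@]2(C)COC(=O)CCc2ccc(O)cc2)[C@]1(C)CCC1=CC(=O)OC1 | target

**Totals.** Total step count: 19. Longest linear sequence: 18 steps (steps 1–14 and 16–19; step 15 is a one-step side branch).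

**Steps most likely to fail**

1. Step 7. The congested 2-siloxydiene, whose internal carbon C5 carries the quaternary C4, may be too slow toward the catalyst-bound trisubstituted enal, or face discrimination may be incomplete. Fallback: starting from 10 and 11, the cycloaddition is promoted with Me2AlCl (CH2Cl2, −78 °C), relying on the higher reactivity of an achiral Lewis acid in place of catalyst control. This should give 12 together with its C8,C9-epimeric cycloadduct F1. Saegusa oxidation of the mixture as in step 8 gives 13 and the C8,C9-epimeric enone aldehyde F2. Because C3 and C4 are fixed, these are diastereomers and are separated by chromatography; the route is rejoined at 13.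

2. Step 8. Transfer of the crowded, fully substituted enol silane to Pd(II) may be slow and lose out to protodesilylation. Fallback: starting from 12, PhSeCl (CH2Cl2, −78 °C) converts the enol silane into the C5 phenylselanyl ketone F3. Oxidation (m-CPBA, −78 °C; then i-Pr2NH, warm) gives the selenoxide F4, whose syn-elimination can only use H-10. The route is rejoined at 13.

3. Step 3. Discrimination between the two enantiotopic carbonyls may be incomplete, which would erode the enantiopurity of C4, or reduction may run on to the diol. Fallback: starting from 2, silylation (TBSCl, imidazole) gives the silyl ether dione F5. NaBH4 (MeOH, −78 °C) should give the racemic cis-hydroxy ketone F6. Lipase-catalysed acylation (lipase PS, vinyl acetate) should, by the usual empirical rule for secondary alcohols, convert the (2R,3R)-enantiomer into the acetate F7 and leave the (2S,3S)-alcohol F8. After separation, CSA/MeOH frees the diol F9, and 2,2-dimethoxypropane closes the acetonide; the route is rejoined at 5.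

Further compounds
F1 | step 7 | C8,C9-epimeric Diels–Alder adduct (3S,4S,8R,9S; C10 mixture) | C[C@@H]1CC(O[Si](C)(C)C(C)(C)C)=C2C(CC[C@@H]3OC(C)(C)OC[C@]23C)[C@@]1(C)C=O
F2 | step 7 | C8,C9-epimeric enone aldehyde (3S,4S,8R,9S) | C[C@@H]1CC(=O)C2=C(CC[C@@H]3OC(C)(C)OC[C@]23C)[C@@]1(C)C=O
F3 | step 8 | C5 phenylselanyl C6 ketone from 12 (C5, C10 mixture) | C[C@H]1CC(=O)C2([Se]c3ccccc3)C(CC[C@@H]3OC(C)(C)OC[C@]23C)[C@]1(C)C=O
F4 | step 8 | selenoxide of F3 | C[C@H]1CC(=O)C2([Se](=O)c3ccccc3)C(CC[C@@H]3OC(C)(C)OC[C@]23C)[C@]1(C)C=O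
F5 | step 3 | 2-{[(tert-butyldimethylsilyl)oxy]methyl}-2-methylcyclohexane-1,3-dione | CC1(CO[Si](C)(C)C(C)(C)C)C(=O)CCCC1=O
F6 | step 3 | (±)-cis-3-hydroxy-2-{[(tert-butyldimethylsilyl)oxy]methyl}-2-methylcyclohexan-1-one (racemate, OH cis to CH2OTBS) | O=C1CCCC(O)C1(C)CO[Si](C)(C)C(C)(C)C
F7 | step 3 | (1R,2R)-2-{[(tert-butyldimethylsilyl)oxy]methyl}-2-methyl-3-oxocyclohexyl acetate | O=C1CCC[C@@H](OC(C)=O)[C@@]1(C)CO[Si](C)(C)C(C)(C)C
F8 | step 3 | (2S,3S)-3-hydroxy-2-{[(tert-butyldimethylsilyl)oxy]methyl}-2-methylcyclohexan-1-one | O=C1CCC[C@H](O)[C@]1(C)CO[Si](C)(C)C(C)(C)C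
F9 | step 3 | (2S,3S)-3-hydroxy-2-(hydroxymethyl)-2-methylcyclohexan-1-one | O=C1CCC[C@H](O)[C@]1(C)CO
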